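## Retrosynthetic overview

1. Target ⇒ α-methylene lactone acid carrying a tridec-12-enyl chain. The keto terminus comes from cross-metathesis with methyl vinyl ketone, and C4 is set by face-selective hydrogenation of the exocyclic C=C.
2. ⇒ trans-5-oxo-2-alkyloxolane-3-carboxylic acid, by carboxylation/decarboxylative Mannich methylenation.
3. ⇒ trans-2-alkyl-3-oxocyclobutane-1-carboxylic acid, by Baeyer–Villiger ring expansion (1,2-shift of C2 from carbon to oxygen with retention).
4. ⇒ 3-oxocyclobutane-1-carboxylic acid + trideca-1,12-diene, by a new desymmetrising, enantioselective anti-Markovnikov α-hydroalkylation that sets both ring stereocentres. The diene comes from Li2CuCl4-catalysed Grignard coupling of 7-bromohept-1-ene and 6-bromohex-1-ene.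
5. Ring order: the four-membered ring is bought; the only ring-forming event is its expansion to the γ-lactone.

Assumption: the SMILES is read as the (2S,3R,4S) lactone (C2 chain trans to C3 CO2H, C3 CO2H cis to C4 CH3). For the new step the dihydroquinine-derived amine is taken to give the (1R,2S) cyclobutanone; its dihydroquinidine-derived pseudoenantiomer is used if the sense proves opposite.

## Route

Step 1
Reactants: 1 7-bromohept-1-ene; 2 6-bromohex-1-ene
Product: 4 trideca-1,12-diene, via hept-6-en-1-ylmagnesium bromide 3 (not isolated)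
Conditions: 1, Mg, THF, 40 °C; then 2, Li2CuCl4 (3 mol%), THF, −10 °C to rt; distil
Reagents that add atoms: magnesium, [Mg] (held in intermediate 3 only, absent from 4)
Why: Kochi-type Li2CuCl4-catalysed coupling of a primary alkyl Grignard reagent with a primary alkyl bromide is reliable for plain chains, the Grignard reagent is made from the C7 bromide because the hept-6-enyl radical cyclises far more slowly than hex-5-enyl during magnesium insertion, and no stereocentre is formed.

Step 2
Reactants: 5 3-oxocyclobutane-1-carboxylic acid; 4 trideca-1,12-diene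
Product: 6 (1R,2S)-3-oxo-2-(tridec-12-en-1-yl)cyclobutane-1-carboxylic acid
Conditions: 9-amino-9-deoxy-epi-dihydroquinine (20 mol%), [Ir(ppy)2(dtbbpy)]PF6 (1 mol%), 2,4,6-iPr3C6H2SH (10 mol%), DME, 450 nm LEDs, 0 °C; diene in fourfold excess, surplus recovered by acid–base extraction
Reagents that add atoms: none
Why: Proposed new method: the primary amine condenses with the strained ketone of 5 to an enamine whose carboxylate is salt-bridged to the protonated quinuclidine; the photoexcited trivalent iridium complex oxidises this enamine (about +0.7 V, too low to decarboxylate the acid) to an electrophilic enaminyl radical cation that adds to the terminal CH2 of 4 from the face opposite the C1 carboxylate; the resulting secondary alkyl radical takes H from the thiol (anti-Markovnikov outcome), divalent iridium reduces the thiyl radical, and hydrolysis releases 6, so the step is a net addition of the α-C–H bond across one alkene in which every atom of 5 and 4 is kept; enantioselectivity is a choice between the two enantiotopic CH2 groups (only one enamine regioisomer has its anti face open in the two-point-bound complex), so later C2 epimerisation through the enamine can only raise the trans ratio and cannot erode ee; the closest known reaction types are the enamine/photoredox/thiol hydrogen-atom-transfer α-alkylation of aldehydes with simple olefins and the organocatalytic enamine desymmetrisation of 3-substituted cyclobutanones (aldol, Michael), which have not been combined on a cyclobutanone or a keto acid.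

Step 3
Reactants: 6 (1R,2S)-3-oxo-2-(tridec-12-en-1-yl)cyclobutane-1-carboxylic acid
Product: 7 (2S,3R)-5-oxo-2-(tridec-12-en-1-yl)oxolane-3-carboxylic acid
Conditions: 30% aq H2O2 (3 equiv), AcOH, 0 °C to rt
Reagents that add atoms: hydrogen peroxide, OO
Why: Baeyer–Villiger ring expansion (Criegee 1,2-shift) in which the strained cyclobutanone reacts with H2O2 without a peracid, the more substituted C2 migrates to oxygen with retention so the S carbinol centre and the trans relationship are carried over unchanged, and the terminal alkene is inert to H2O2 under these conditions.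

Step 4
Reactants: 7 (2S,3R)-5-oxo-2-(tridec-12-en-1-yl)oxolane-3-carboxylic acid
Product: 9 (2S,3R)-4-methylidene-5-oxo-2-(tridec-12-en-1-yl)oxolane-3-carboxylic acid, via 4-carboxy lactone diacid 8 (not isolated)
Conditions: MeOMgOCO2Me (2 M in DMF, excess), 135 °C, 60 h; cold 10% aq HCl; then 37% aq HCHO, PhNHMe, NaOAc, AcOH, rt
Reagents that add atoms: formaldehyde, C=O; methoxymagnesium methyl carbonate, COC(=O)O[Mg]OC (its CO2 unit is held in intermediate 8 only)
Why: Stiles carboxylation followed by decarboxylative Mannich methylenation is the standard α-methylenation of free paraconic acids, the magnesium chelate activates only the lactone α-carbon, and C2 and C3 are untouched (trans is also the thermodynamic arrangement).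

Step 5
Reactants: 9 (2S,3R)-4-methylidene-5-oxo-2-(tridec-12-en-1-yl)oxolane-3-carboxylic acid; 10 but-3-en-2-one
Product: 12 (2S,3R,4S)-4-methyl-5-oxo-2-(14-oxopentadecyl)oxolane-3-carboxylic acid, via enone acid 11 (not isolated)
Conditions: second-generation Hoveyda–Grubbs catalyst RuCl2(H2IMes)(=CH-C6H4-2-OiPr) (5 mol%), enone in fivefold excess, CH2Cl2, 40 °C; evaporate volatiles; then H2 (1 atm), 10% Pd/C, EtOAc, rt; neutral work-up
Reagents that add atoms: none
Why: Olefin cross-metathesis of the terminal alkene with the electron-poor enone is E-selective while the hindered 1,1-disubstituted α-methylene lactone is a very slow metathesis partner, and the following heterogeneous hydrogenation saturates the enone C=C and delivers H2 to the exocyclic methylene from the face anti to the adjacent C3 carboxyl, which gives the 3,4-cis methyl group (4S) and leaves the ketone untouched.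

## Compound list

1 | 7-bromohept-1-ene | C=CCCCCCBr | starting material
2 | 6-bromohex-1-ene | C=CCCCCBr | starting material
3 | hept-6-en-1-ylmagnesium bromide | C=CCCCCC[Mg]Br | intermediate
4 | trideca-1,12-diene | C=CCCCCCCCCCC=C | intermediate
5 | 3-oxocyclobutane-1-carboxylic acid | O=C1CC(C(=O)O)C1 | starting material
6 | (1R,2S)-3-oxo-2-(tridec-12-en-1-yl)cyclobutane-1-carboxylic acid (chain trans to CO2H) | C=CCCCCCCCCCCC[C@@H]1C(=O)C[C@H]1C(=O)O | intermediate
7 | (2S,3R)-5-oxo-2-(tridec-12-en-1-yl)oxolane-3-carboxylic acid | C=CCCCCCCCCCCC[C@@H]1OC(=O)C[C@H]1C(=O)O | intermediate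
8 | (2S,3R,4RS)-5-oxo-2-(tridec-12-en-1-yl)oxolane-3,4-dicarboxylic acid (formed as its magnesium chelate) | C=CCCCCCCCCCCC[C@@H]1OC(=O)C(C(=O)O)[C@H]1C(=O)O | intermediate
9 | (2S,3R)-4-methylidene-5-oxo-2-(tridec-12-en-1-yl)oxolane-3-carboxylic acid | C=CCCCCCCCCCCC[C@@H]1OC(=O)C(=C)[C@H]1C(=O)O | intermediate
10 | but-3-en-2-one (methyl vinyl ketone) | CC(=O)C=C | starting material
11 | (2S,3R)-4-methylidene-5-oxo-2-[(12E)-14-oxopentadec-12-en-1-yl]oxolane-3-carboxylic acid | CC(=O)/C=C/CCCCCCCCCCC[C@@H]1OC(=O)C(=C)[C@H]1C(=O)O | intermediate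
12 | (2S,3R,4S)-4-methyl-5-oxo-2-(14-oxopentadecyl)oxolane-3-carboxylic acid | CC(=O)CCCCCCCCCCCCC[C@@H]1OC(=O)[C@@H](C)[C@H]1C(=O)O | target

## Step count and risks

Total steps: 5. Longest linear sequence: 5 (1 → 4 → 6 → 7 → 9 → 12).

**Step 2 (new reaction).** Risks: the hydroalkylation has no precedent on this substrate; a second alkylation at C4 or at the far alkene of 4 is possible; the ee is unproven. The fallback sets out from 4 and 5 and comes back at 6, using only known chemistry. Radical anti-Markovnikov hydrobromination of excess 4 (HBr, dibenzoyl peroxide, hexane, 0 °C) gives 13-bromotridec-1-ene F1. Acid 5 and 1,1-dimethylhydrazine give 3-(2,2-dimethylhydrazinylidene)cyclobutane-1-carboxylic acid F2. Its dianion (LiN(iPr)2, 2.2 equiv, THF, −78 °C) is alkylated by F1 anti to the carboxylate to give racemic trans 3-(2,2-dimethylhydrazinylidene)-2-(tridec-12-en-1-yl)cyclobutane-1-carboxylic acid F3. Two-phase aqueous oxalic acid frees racemic trans 3-oxo-2-(tridec-12-en-1-yl)cyclobutane-1-carboxylic acid F4. Preparative chiral SFC then delivers 6 (at most half of the material).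

**Step 5 (metathesis next to the α-methylene lactone, then face-selective hydrogenation).** Risks: the methylene lactone may enter metathesis; Pd/C may move the exocyclic C=C into the ring before reduction; the C4 epimers are hard to separate. The fallback sets out from 7 and comes back at 12, and does the metathesis before the methylene lactone exists, with the ketone masked. Cross-metathesis of 7 with 2-methyl-2-vinyl-1,3-dioxolane (RuCl2(H2IMes)(=CH-C6H4-2-OiPr), CH2Cl2, 40 °C) gives (2S,3R)-2-[(12E)-13-(2-methyl-1,3-dioxolan-2-yl)tridec-12-en-1-yl]-5-oxooxolane-3-carboxylic acid F7. The conditions of step 4, with a cold aqueous citric acid work-up in place of HCl to spare the ketal, carry it through the corresponding 4-carboxy diacid F8 to the α-methylene ketal acid F9. Hydrogenation (H2, 10% Pd/C, EtOAc) gives (2S,3R,4S)-4-methyl-2-[13-(2-methyl-1,3-dioxolan-2-yl)tridecyl]-5-oxooxolane-3-carboxylic acid F10. Aqueous HCl in THF removes the ketal to give 12.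

**Step 4 (long heating with the magnesium carbonate reagent, moderate yields typical).** The fallback sets out from 7 and comes back at 9. The dianion of 7 (LiN(SiMe3)2, 2.2 equiv, THF, −78 °C) is trapped with dimethylmethylideneammonium iodide to give (2S,3R)-4-[(dimethylamino)methyl]-5-oxo-2-(tridec-12-en-1-yl)oxolane-3-carboxylic acid F5. Methyl iodide in MeOH converts it to the trimethylammonium iodide F6. Aqueous NaHCO3/EtOAc then eliminates trimethylamine to give 9.

## Further compounds

F1 | step 2 | 13-bromotridec-1-ene | C=CCCCCCCCCCCCBr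
F2 | step 2 | 3-(2,2-dimethylhydrazinylidene)cyclobutane-1-carboxylic acid | CN(C)N=C1CC(C(=O)O)C1
F3 | step 2 | racemic trans 3-(2,2-dimethylhydrazinylidene)-2-(tridec-12-en-1-yl)cyclobutane-1-carboxylic acid, (1R,2S) plus (1S,2R) | C=CCCCCCCCCCCC[C@@H]1C(=NN(C)C)C[C@H]1C(=O)O.C=CCCCCCCCCCCC[C@H]1C(=NN(C)C)C[C@@H]1C(=O)O
F4 | step 2 | racemic trans 3-oxo-2-(tridec-12-en-1-yl)cyclobutane-1-carboxylic acid, 6 plus its (1S,2R) mirror image | C=CCCCCCCCCCCC[C@@H]1C(=O)C[C@H]1C(=O)O.C=CCCCCCCCCCCC[C@H]1C(=O)C[C@@H]1C(=O)O
F5 | step 4 | (2S,3R)-4-[(dimethylamino)methyl]-5-oxo-2-(tridec-12-en-1-yl)oxolane-3-carboxylic acid (C4 epimers) | C=CCCCCCCCCCCC[C@@H]1OC(=O)C(CN(C)C)[C@H]1C(=O)O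
F6 | step 4 | {[(4R,5S)-4-carboxy-2-oxo-5-(tridec-12-en-1-yl)oxolan-3-yl]methyl}trimethylammonium iodide (C3 epimers) | C=CCCCCCCCCCCC[C@@H]1OC(=O)C(C[N+](C)(C)C)[C@H]1C(=O)O.[I-]
F7 | step 5 | (2S,3R)-2-[(12E)-13-(2-methyl-1,3-dioxolan-2-yl)tridec-12-en-1-yl]-5-oxooxolane-3-carboxylic acid | CC2(OCCO2)/C=C/CCCCCCCCCCC[C@@H]1OC(=O)C[C@H]1C(=O)O
F8 | step 5 | (2S,3R,4RS)-2-[(12E)-13-(2-methyl-1,3-dioxolan-2-yl)tridec-12-en-1-yl]-5-oxooxolane-3,4-dicarboxylic acid | CC2(OCCO2)/C=C/CCCCCCCCCCC[C@@H]1OC(=O)C(C(=O)O)[C@H]1C(=O)O
F9 | step 5 | (2S,3R)-4-methylidene-2-[(12E)-13-(2-methyl-1,3-dioxolan-2-yl)tridec-12-en-1-yl]-5-oxooxolane-3-carboxylic acid | CC2(OCCO2)/C=C/CCCCCCCCCCC[C@@H]1OC(=O)C(=C)[C@H]1C(=O)O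
F10 | step 5 | (2S,3R,4S)-4-methyl-2-[13-(2-methyl-1,3-dioxolan-2-yl)tridecyl]-5-oxooxolane-3-carboxylic acid | CC2(OCCO2)CCCCCCCCCCCCC[C@@H]1OC(=O)[C@@H](C)[C@H]1C(=O)O
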